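The route buys the whole diaryl ether skeleton as 2-phenoxyphenol and disconnects only C–Br bonds. The key step exploits the bridging ether oxygen, whose two ortho carbons, C3 of the phenol ring (ring A) and C2' of the phenoxy ring (ring B), carry the two bromines that electrophilic substitution cannot deliver. Double ortho-lithiation of the triisopropylsilyl ether of 2-phenoxyphenol, followed by quenching with 1,2-dibromotetrafluoroethane, installs both C–Br bonds in one flask. The precursor is simply the O-silylated ether; the bulky silyl group masks the phenol and keeps base away from C6. After desilylation, the free hydroxyl steers the last two bromines to C4 and C6.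

Key step: step 2

Remark on stereochemistry: the target has no stereocentre and its diaryl ether axis rotates freely, so it is achiral and no step has to control configuration.

Remark on structure and naming: ring A is numbered from the oxygen-bearing carbon (C1), with the aryloxy group at C2. The dibromide formed in the key step is therefore the 3-bromo-2-(2-bromophenoxy) isomer, with bromine next to the aryloxy carbon. A name of the type "2-bromo-6-(2-bromophenoxy)phenoxy" would describe the wrong regioisomer and is not used.

Design remark: the triisopropylsilyl ether is kept as the mask. A smaller silyl group would be open to butyl attack at silicon and to silyl migration, and a coordinating mask (acetal, carbamate) would pull the base to C6.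

Step 1
Reactants: 1 2-phenoxyphenol; 2 chlorotriisopropylsilane
Product: 3 triisopropyl(2-phenoxyphenoxy)silane
Conditions: TIPSCl (1.2 equiv), imidazole (2.5 equiv), DMF, rt
Reagents that add atoms: chlorotriisopropylsilane (2), CC(C)[Si](Cl)(C(C)C)C(C)C
Why: Imidazole-mediated O-silylation of a phenol (silyl ether formation through the N-silylimidazolium) is reliable for ortho-substituted phenols, and nothing else in 1 can react.

Step 2
Reactants: 3 triisopropyl(2-phenoxyphenoxy)silane; 4 1,2-dibromotetrafluoroethane
Product: 6 [3-bromo-2-(2-bromophenoxy)phenoxy]triisopropylsilane, via dilithio silyl ether 5 (not isolated)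
Conditions: n-BuLi (2.6 equiv), TMEDA (2.6 equiv), Et2O, 0 °C → rt; then BrCF2CF2Br (3 equiv), −78 °C → rt
Reagents that add atoms: 1,2-dibromotetrafluoroethane (4), FC(F)(Br)C(F)(F)Br; n-butyllithium, [Li]CCCC (supplies the lithium of intermediate 5 only)
Why: Directed ortho-metalation: the TMEDA-activated butyllithium binds the diaryl ether oxygen and removes the neighbouring proton on each ring, giving the oxygen-bridged dilithio species 5, whose two C–Li bonds then attack bromine of the perhaloalkane, which collapses to lithium bromide and tetrafluoroethylene. The closest known reactions are the 2,2'-dilithiation of diphenyl ether with n-BuLi/TMEDA followed by electrophile quench and the bromination of aryllithiums with 1,2-dibromotetrahaloethanes. No ring is closed and no stereocentre is created; the step forms only the C3–Br and C2'–Br bonds. The selectivity required is C3 over C6 on ring A (ring B offers only equivalent ortho positions): the ether oxygen is the sole good lithium ligand, the lithium already at C2' holds the second equivalent of base next to C3, and the triisopropylsilyl group both makes its own oxygen a poor donor and screens C6. The same bulk should prevent butyl attack at silicon and anionic silyl migration during the metalation, and the cold quench with excess reagent limits addition of aryllithium to the liberated fluoroalkene.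

Step 3
Reactants: 6 [3-bromo-2-(2-bromophenoxy)phenoxy]triisopropylsilane
Product: 7 3-bromo-2-(2-bromophenoxy)phenol
Conditions: TBAF (1.1 equiv), THF, 0 °C; then 1 M HCl
Reagents that add atoms: none
Why: Fluoride-induced desilylation: fluoride attacks silicon to form the strong Si–F bond and expels the phenoxide, while the aryl bromides and the diaryl ether are inert to fluoride at 0 °C.

Step 4
Reactants: 7 3-bromo-2-(2-bromophenoxy)phenol; 8 bromine
Product: 9 3,4,6-tribromo-2-(2-bromophenoxy)phenol
Conditions: Br2 (2.05 equiv, dropwise), AcOH, rt; aq Na2S2O3
Reagents that add atoms: bromine (8), BrBr
Why: Electrophilic aromatic bromination directed by the free hydroxyl: C4 (para) and C6 (ortho) are its only open activated positions, C5 is meta to it, and ring B, which has no hydroxyl and is deactivated by its bromine and its electron-poor aryloxy partner, should not compete when two equivalents are used.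

Compound list
1 | 2-phenoxyphenol | Oc1ccccc1Oc1ccccc1 | starting material
2 | chlorotriisopropylsilane | CC(C)[Si](Cl)(C(C)C)C(C)C | starting material
3 | triisopropyl(2-phenoxyphenoxy)silane | CC(C)[Si](C(C)C)(C(C)C)Oc1ccccc1Oc1ccccc1 | intermediate
4 | 1,2-dibromotetrafluoroethane | FC(F)(Br)C(F)(F)Br | starting material
5 | [3-lithio-2-(2-lithiophenoxy)phenoxy]triisopropylsilane (dilithio silyl ether, formed and consumed in the flask) | CC(C)[Si](C(C)C)(C(C)C)Oc1cccc([Li])c1Oc1ccccc1[Li] | intermediate
6 | [3-bromo-2-(2-bromophenoxy)phenoxy]triisopropylsilane | CC(C)[Si](C(C)C)(C(C)C)Oc1cccc(Br)c1Oc1ccccc1Br | intermediate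
7 | 3-bromo-2-(2-bromophenoxy)phenol | Oc1cccc(Br)c1Oc1ccccc1Br | intermediate
8 | bromine | BrBr | starting material
9 | 3,4,6-tribromo-2-(2-bromophenoxy)phenol | Oc1c(Br)cc(Br)c(Br)c1Oc1ccccc1Br | target

Total step count: 4
Longest linear sequence: 4 steps (1 → 3 → 6 → 7 → 9)

Steps most likely to fail

1. Step 2 (key step). Deprotonation at C6 of ring A in place of C3, an incomplete second metalation, or transfer of the silyl group to carbon would leave isomeric or under-brominated ethers that are hard to separate. The fallback uses known chemistry and forms the ether bond with both ortho bromines already in place. It gives up the bought ether, so it sets out from no numbered compound but from commercial 1-bromo-2-iodobenzene and 2-bromo-6-methoxyphenol, and it comes back to the route at 7. 1-Bromo-2-iodobenzene is oxidised with mCPBA and TsOH·H2O in MeCN and the resulting iodine(III) species is trapped with 1,3,5-trimethoxybenzene to give (2-bromophenyl)(2,4,6-trimethoxyphenyl)iodonium tosylate F1. Its 2-bromophenyl group is transferred to the potassium salt of 2-bromo-6-methoxyphenol (t-BuOK, THF, rt → 40 °C; metal-free O-arylation in which the electron-rich trimethoxyphenyl group stays on iodine) to give 1-bromo-2-(2-bromophenoxy)-3-methoxybenzene F2. BBr3 in CH2Cl2 (−78 → 0 °C) then cleaves the methyl ether to 7.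

2. Step 4. Bromination could run on to the para position of ring B, or stall after the first bromine on ring A, so that a mixture of tri-, tetra- and pentabromides results. The fallback sets out from 7 and comes back at 9, and it adds the two bromines one at a time with reagents that react only with free phenols. Tetrabutylammonium tribromide (1 equiv, CH2Cl2/MeOH, rt) should brominate para to the hydroxyl and give 3,4-dibromo-2-(2-bromophenoxy)phenol F3. NBS (1 equiv) with catalytic diisopropylamine in CH2Cl2 at 0 °C, an amine-mediated ortho-bromination of phenols, should then place the last bromine at C6 to give 9.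

3. Step 1. Silyl transfer to a phenol oxygen crowded by the neighbouring phenoxy group could be slow and incomplete, and residual free phenol would consume base in step 2. The fallback sets out from 2 and comes back at 3, and it silylates an unhindered phenol first and forms the diaryl ether afterwards. Commercial catechol is monosilylated with 2 (1 equiv, imidazole, DMF, 0 °C) to 2-[(triisopropylsilyl)oxy]phenol F4. Its potassium phenoxide (t-BuOK, THF, rt) is then O-phenylated with diphenyliodonium triflate to give 3.

Further compounds
F1 | step 2 | (2-bromophenyl)(2,4,6-trimethoxyphenyl)iodonium tosylate | COc1cc(OC)c([I+]c2ccccc2Br)c(OC)c1.Cc1ccc(cc1)S(=O)(=O)[O-]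
F2 | step 2 | 1-bromo-2-(2-bromophenoxy)-3-methoxybenzene | COc1cccc(Br)c1Oc1ccccc1Br
F3 | step 4 | 3,4-dibromo-2-(2-bromophenoxy)phenol | Oc1ccc(Br)c(Br)c1Oc1ccccc1Br
F4 | step 1 | 2-[(triisopropylsilyl)oxy]phenol | CC(C)[Si](C(C)C)(C(C)C)Oc1ccccc1O
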